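## Retrosynthetic overview

1. The strategy rests on ring B, the benzo ring of the central dihydrobenzofuran (DHB2): B1 carries C2 of the stilbene-side dihydrobenzofuran (DHB1) para to the ring oxygen on B4, B5 carries C3 of DHB2, and nothing else joins the two halves, so ring B is cut into three alkyne units (bonds B2–B3, B4–B5, B6–B1).
2. Target 35 ⇐ nonamethyl ether 34 (BBr3) ⇐ ring A bromide 32 + 4-methoxystyrene (Heck) ⇐ ring B silane 31 (protodesilylation) ⇐ (2+2+2) cycloaddition of the silylated ynol ether diyne 30 with the 2-ethynyl dihydrobenzofuran 14.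
3. Diyne 30 ⇐ anti homopropargylic alcohol 25 (ynol ether from trichloroethylene) ⇐ chiral allenylzinc from propargylic mesylate 22 + 4-methoxybenzaldehyde ⇐ ring C aldehyde 19.
4. Both outer units come from one aldehyde 12, made by an asymmetric (4+1) annulation of an ortho-quinone methide with a chiral ammonium ylide: 12 gives alkyne 14 by Ohira–Bestmann homologation and, after oxidation and decarboxylative arylation, the DHB3 bromide 17 and aldehyde 19.
5. Ring order: the furan rings of DHB1 and DHB3 on a purchased arene (rings A and C), then ring B together with the furan ring of DHB2 in the key step; the stilbene and the nine phenols come last.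

Key step: step 17

Assumption: the quinidine-derived ylide of step 6 and the (R,R) ligand of step 12 are taken to give the (2R,3R) and (S) products drawn; if a test run shows the opposite sense, the quinine-derived salt or the (S,S) ligand is used and nothing else changes.

## Route

Step 1
Reactants: 1 1-bromo-3,5-dimethoxybenzene
Product: 2 2-bromo-4,6-dimethoxybenzaldehyde
Conditions: POCl3, DMF, 0 → 90 °C; then H2O
Reagents that add atoms: N,N-dimethylformamide CN(C)C=O; water O
Why: Vilsmeier–Haack formylation should go at C2, para to one methoxy group and ortho to the other and less hindered than the position between the two methoxy groups, and the minor isomer is removed by crystallisation.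

Step 2
Reactants: 2 2-bromo-4,6-dimethoxybenzaldehyde
Product: 3 2-bromo-6-hydroxy-4-methoxybenzaldehyde
Conditions: BCl3 (1.1 equiv), CH2Cl2, −78 → 0 °C; then H2O
Reagents that add atoms: none
Why: chelation-directed Lewis-acid ether cleavage, in which BCl3 bound to the aldehyde oxygen removes only the ortho methyl ether and leaves the para methoxy group and the bromide.

Step 3
Reactants: 1 1-bromo-3,5-dimethoxybenzene; 3 2-bromo-6-hydroxy-4-methoxybenzaldehyde
Product: 5 3-bromo-2-[(3,5-dimethoxyphenyl)(hydroxy)methyl]-5-methoxyphenol (racemic), via Grignard reagent 4 (not isolated)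
Conditions: Mg, THF, 50 °C (2.3 equiv of 4); then 3, THF, 0 °C → rt; then H2O
Reagents that add atoms: none
Why: Grignard addition to the aldehyde, one equivalent of 4 being spent on the phenol; the carbinol centre is formed racemic and is destroyed in step 6.

Step 4
Reactants: 5 3-bromo-2-[(3,5-dimethoxyphenyl)(hydroxy)methyl]-5-methoxyphenol
Product: 6 3-bromo-2-[(3,5-dimethoxyphenyl)(4-methylbenzenesulfonyl)methyl]-5-methoxyphenol (racemic)
Conditions: p-TolSO2Na (1.5 equiv), HCO2H, CH2Cl2/H2O, rt
Reagents that add atoms: sodium 4-methylbenzenesulfinate [Na+].Cc1ccc(cc1)S(=O)[O-]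
Why: acid-promoted SN1 substitution of the ortho-hydroxy, para-methoxy benzhydrol by sulfinate at sulfur gives the stable sulfone that later releases the ortho-quinone methide under base.

Step 5
Reactants: 7 quinidine; 8 2-bromo-N,N-diethylacetamide
Product: 9 N-[2-(diethylamino)-2-oxoethyl]quinidinium bromide
Conditions: THF, rt → 50 °C
Reagents that add atoms: none
Why: Menshutkin alkylation at the quinuclidine nitrogen, the more nucleophilic of the two nitrogens, gives the amide-stabilised ammonium ylide precursor with the alkaloid as chiral leaving group.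

Step 6
Reactants: 6 the sulfone; 9 the quinidinium bromide
Product: 11 (2R,3R)-4-bromo-3-(3,5-dimethoxyphenyl)-N,N-diethyl-6-methoxy-2,3-dihydro-1-benzofuran-2-carboxamide, via ortho-quinone methide 10 (not isolated)
Conditions: Cs2CO3 (2.5 equiv), CH2Cl2, rt
Reagents that add atoms: none
Why: formal (4+1) annulation of a chiral ammonium ylide with an ortho-quinone methide: base eliminates sulfinate from 6 to give 10, the ylide adds to the methide carbon with facial control by the cinchona ammonium group (this sets C3 as R), and the phenoxide closes the furan ring by 5-exo-tet SN2 displacement of quinidine to give the trans ring with C2 as R.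

Step 7
Reactants: 11 the trans amide
Product: 12 (2R,3R)-4-bromo-3-(3,5-dimethoxyphenyl)-6-methoxy-2,3-dihydro-1-benzofuran-2-carbaldehyde
Conditions: Cp2Zr(H)Cl (1.6 equiv), THF, rt; then H2O/silica
Reagents that add atoms: none
Why: reduction of the tertiary amide with Cp2Zr(H)Cl stops at a zirconium hemiaminal that gives the aldehyde on work-up, leaves the aryl bromide alone and, trans being the more stable arrangement at C2, does not endanger the configuration.

Step 8
Reactants: 12 the aldehyde; 13 dimethyl (1-diazo-2-oxopropyl)phosphonate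
Product: 14 (2R,3R)-4-bromo-3-(3,5-dimethoxyphenyl)-2-ethynyl-6-methoxy-2,3-dihydro-1-benzofuran
Conditions: K2CO3, MeOH, 0 °C → rt
Reagents that add atoms: none
Why: Ohira–Bestmann (Seyferth–Gilbert) homologation turns the aldehyde into the terminal alkyne, and C2 stays trans to the C3 aryl group because that is the thermodynamic epimer of the aldehyde under the basic conditions.

Step 9
Reactants: 12 the aldehyde
Product: 15 (2R,3R)-4-bromo-3-(3,5-dimethoxyphenyl)-6-methoxy-2,3-dihydro-1-benzofuran-2-carboxylic acid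
Conditions: NaClO2, NaH2PO4, 2-methyl-2-butene, t-BuOH/H2O, rt
Reagents that add atoms: sodium chlorite [Na+].[O-]Cl=O
Why: Pinnick oxidation is selective for the aldehyde, and the alkene scavenger removes hypochlorous acid before it can chlorinate the methoxy arenes.

Step 10
Reactants: 15 the acid; 16 4-iodoanisole
Product: 17 (2R,3R)-4-bromo-3-(3,5-dimethoxyphenyl)-6-methoxy-2-(4-methoxyphenyl)-2,3-dihydro-1-benzofuran
Conditions: Ir[dF(CF3)ppy]2(dtbbpy)PF6 (1 mol%), NiCl2·glyme (10 mol%), dtbbpy (15 mol%), Cs2CO3, DMF, blue LEDs, rt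
Reagents that add atoms: none
Why: photoredox/nickel decarboxylative arylation of an α-oxy acid: oxidation of the carboxylate and loss of CO2 give the C2 radical, which is captured by the aryl nickel species from 4-iodoanisole (oxidative addition of the aryl iodide to zerovalent nickel outruns that of the hindered ring bromide), and reductive elimination should place the aryl group anti to the C3 aryl group, so C2 is set trans (R) by the untouched C3 centre.

Step 11
Reactants: 17 the DHB3 bromide
Product: 19 (2R,3R)-3-(3,5-dimethoxyphenyl)-6-methoxy-2-(4-methoxyphenyl)-2,3-dihydro-1-benzofuran-4-carbaldehyde, via aryllithium 18 (not isolated)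
Conditions: n-BuLi (1.05 equiv), THF, −78 °C; then DMF, −78 → 0 °C; then H2O
Reagents that add atoms: N,N-dimethylformamide CN(C)C=O
Why: bromine–lithium exchange, faster at −78 °C than deprotonation at C2, followed by formylation of the aryllithium with DMF gives the ring C aldehyde.

Step 12
Reactants: 19 the ring C aldehyde; 20 ethynyl(trimethyl)silane
Product: 21 (1S)-propargylic alcohol (ring C–CH(OH)–C≡C–SiMe3)
Conditions: (R,R)-ProPhenol (20 mol%), Me2Zn (3 equiv), Ph3PO (40 mol%), toluene, 0 °C → rt; then H2O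
Reagents that add atoms: none
Why: catalytic asymmetric alkynylation of the aryl aldehyde by the alkynylzinc formed in situ within the dinuclear zinc–ProPhenol complex should set the carbinol centre as S by catalyst control, and the minor epimer is a diastereomer that chromatography removes.

Step 13
Reactants: 21 the (1S)-propargylic alcohol
Product: 22 (1S)-propargylic methanesulfonate
Conditions: MsCl, Et3N, CH2Cl2, −78 °C
Reagents that add atoms: methanesulfonyl chloride CS(Cl)(=O)=O
Why: O-sulfonylation with retention; both ring C oxygens are meta to the carbinol carbon, so the benzylic propargylic mesylate should not ionise at low temperature and is used crude at once.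

Step 14
Reactants: 22 the mesylate; 23 4-methoxybenzaldehyde
Product: 25 (1R,2R)-anti homopropargylic alcohol (4-MeOC6H4–CH(OH)–CH(ring C)–C≡C–SiMe3), via allenylzinc 24 (not isolated)
Conditions: Pd(OAc)2 (5 mol%), PPh3 (5 mol%), Et2Zn (3 equiv), THF, −78 → −20 °C; then H2O
Reagents that add atoms: none
Why: Marshall propargylation: zerovalent palladium displaces the mesylate anti (SN2′), transmetalation with Et2Zn gives the (M)-allenylzinc 24, and 24 adds to the aldehyde through a cyclic SE2′ transition state on the metal-bearing face (net inversion at the propargylic carbon, which becomes C3 of DHB2) with the allene aryl group and the aldehyde aryl group apart, which gives the anti isomer and sets the carbinol carbon (C2 of DHB2) as R.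

Step 15
Reactants: 25 the anti homopropargylic alcohol; 26 trichloroethylene
Product: 29 triethylsilyl ynol ether of 25 (Et3Si–C≡C–O–CH(Ar)–CH(ring C)–C≡C–SiMe3), via dichlorovinyl ether 27 (not isolated), via lithium alkynyl ether 28 (not isolated)
Conditions: KH, THF, 0 °C; 26, −40 °C → rt; then n-BuLi (2.2 equiv), −78 → −40 °C; then Et3SiCl, −78 → 0 °C
Reagents that add atoms: chlorotriethylsilane CC[Si](Cl)(CC)CC
Why: ynol ether synthesis from trichloroethylene: the potassium alkoxide adds to dichloroacetylene formed in situ to give the (E)-1,2-dichlorovinyl ether, n-BuLi effects elimination and chlorine–lithium exchange, and the lithium alkynyl ether is silylated at carbon; the carbinol C–O bond is never broken, so both centres are kept, and the trimethylsilyl cap keeps the other alkyne from being metalated.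

Step 16
Reactants: 29 the bis-silylated diyne
Product: 30 (1R,2S)-diyne Et3Si–C≡C–O–CH(4-MeOC6H4)–CH(ring C)–C≡CH
Conditions: K2CO3 (0.2 equiv), MeOH/THF, 0 °C
Reagents that add atoms: none
Why: base-catalysed methanolysis of alkynylsilanes is much faster for trimethylsilyl than for triethylsilyl, so the carbon alkyne should be set free while the silicon on the ynol ether stays; 30 is kept cold and used at once because alkynyl ethers rearrange on warming.

Step 17
Reactants: 30 the ynol ether diyne; 14 the 2-ethynyl dihydrobenzofuran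
Product: 31 tris-dihydrobenzofuran with triethylsilyl on B3 of ring B and bromide on ring A
Conditions: Cp*RuCl(cod) (10 mol%), 14 (2 equiv), ClCH2CH2Cl, rt, slow addition of 30
Reagents that add atoms: none
Why: The two tethered alkynes of 30 couple oxidatively on the Cp*RuCl fragment (divalent ruthenium) to a ruthenacyclopentadiene, which forms B4–B5 and thereby closes the five-membered O–C2–C3 ring of DHB2 through the tether, as in any 1,6-diyne; alkyne 14 then inserts and reductive elimination forms B6–B1 and B2–B3, closing ring B as a new benzene by (2+2+2) annulation. The closest known reactions are the Cp*RuCl(cod)-catalysed cycloadditions of unsymmetrical 1,6-diynes with terminal alkynes and the rhodium-catalysed cycloadditions of alkynyl-ether-tethered 1,6-diynes to fused benzofurans. No stereocentre is formed: C2 and C3 of DHB2 were set in the open chain in step 14 and, like the centres of DHB1 and DHB3, are not touched under neutral, non-oxidising conditions at room temperature, which also keeps the heat-sensitive ynol ether intact. The step needs regioselectivity, and the triethylsilyl group on the ynol ether terminus secures it: 14 inserts on the side of the unsubstituted terminus with its substituent on the carbon that bonds to B6, so silicon (B3) and DHB1 (B1, para to the ring oxygen) end up meta. It also needs cross- over self-cycloaddition of the diyne, which is secured by adding 30 slowly to an excess of 14, a hindered monoalkyne that does not trimerise by itself.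

Step 18
Reactants: 31 the ring B silane
Product: 32 tris-dihydrobenzofuran ring A bromide (H on B3)
Conditions: Bu4NF·3H2O (5 equiv), DMF, 80 °C
Reagents that add atoms: none
Why: fluoride-induced ipso-protodesilylation: fluoride attacks silicon and the aryl anion, stabilised inductively by the ortho ring oxygen on B4, is protonated by water, without the acid that could ionise the benzylic C2–O bonds of the three dihydrobenzofurans.

Step 19
Reactants: 32 the ring A bromide; 33 4-methoxystyrene
Product: 34 nonamethyl ether of the target, (E)-stilbene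
Conditions: Pd2(dba)3 (3 mol%), [HP(t-Bu)3]BF4 (12 mol%), Cy2NMe, dioxane, 90 °C
Reagents that add atoms: none
Why: Mizoroki–Heck reaction of the hindered aryl bromide with the styrene, in which syn carbopalladation at the terminal carbon and syn β-hydride elimination give the (E)-stilbene.

Step 20
Reactants: 34 the nonamethyl ether
Product: 35 the target CNP0184803.1
Conditions: BBr3 (20 equiv), CH2Cl2, −78 → 0 °C; then H2O
Reagents that add atoms: none
Why: Lewis-acid cleavage of the nine aryl methyl ethers by BBr3 (bromide attacks the O-methyl of the boron-bound ether), run cold and quenched early so that the benzylic ether bonds of the three dihydrobenzofurans and the stilbene are kept; the all-trans rings are the thermodynamic arrangement at each C2.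

## Compound list

In the names, "DHB3-yl" stands for (2R,3R)-3-(3,5-dimethoxyphenyl)-6-methoxy-2-(4-methoxyphenyl)-2,3-dihydro-1-benzofuran-4-yl.

1 | 1-bromo-3,5-dimethoxybenzene | COc1cc(Br)cc(OC)c1 | starting material
2 | 2-bromo-4,6-dimethoxybenzaldehyde | O=Cc1c(Br)cc(OC)cc1OC | intermediate
3 | 2-bromo-6-hydroxy-4-methoxybenzaldehyde | O=Cc1c(Br)cc(OC)cc1O | intermediate
4 | (3,5-dimethoxyphenyl)magnesium bromide | COc1cc([Mg]Br)cc(OC)c1 | intermediate
5 | 3-bromo-2-[(3,5-dimethoxyphenyl)(hydroxy)methyl]-5-methoxyphenol (racemic) | OC(c1cc(OC)cc(OC)c1)c1c(Br)cc(OC)cc1O | intermediate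
6 | 3-bromo-2-[(3,5-dimethoxyphenyl)(4-methylbenzenesulfonyl)methyl]-5-methoxyphenol (racemic) | Cc1ccc(cc1)S(=O)(=O)C(c1cc(OC)cc(OC)c1)c1c(Br)cc(OC)cc1O | intermediate
7 | quinidine | COC1=CC2=C(C=CN=C2C=C1)[C@@H]([C@H]3C[C@@H]4CCN3C[C@@H]4C=C)O | starting material
8 | 2-bromo-N,N-diethylacetamide | CCN(CC)C(=O)CBr | starting material
9 | N-[2-(diethylamino)-2-oxoethyl]quinidinium bromide | COC1=CC2=C(C=CN=C2C=C1)[C@@H]([C@H]3C[C@@H]4CC[N+]3(CC(=O)N(CC)CC)C[C@@H]4C=C)O.[Br-] | intermediate
10 | 5-bromo-6-[(3,5-dimethoxyphenyl)methylidene]-3-methoxycyclohexa-2,4-dien-1-one (ortho-quinone methide) | O=C1C=C(OC)C=C(Br)C1=Cc1cc(OC)cc(OC)c1 | intermediate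
11 | (2R,3R)-4-bromo-3-(3,5-dimethoxyphenyl)-N,N-diethyl-6-methoxy-2,3-dihydro-1-benzofuran-2-carboxamide | CCN(CC)C(=O)[C@@H]1Oc2cc(OC)cc(Br)c2[C@H]1c1cc(OC)cc(OC)c1 | intermediate
12 | (2R,3R)-4-bromo-3-(3,5-dimethoxyphenyl)-6-methoxy-2,3-dihydro-1-benzofuran-2-carbaldehyde | O=C[C@@H]1Oc2cc(OC)cc(Br)c2[C@H]1c1cc(OC)cc(OC)c1 | intermediate
13 | dimethyl (1-diazo-2-oxopropyl)phosphonate | COP(=O)(OC)C(=[N+]=[N-])C(C)=O | starting material
14 | (2R,3R)-4-bromo-3-(3,5-dimethoxyphenyl)-2-ethynyl-6-methoxy-2,3-dihydro-1-benzofuran | C#C[C@@H]1Oc2cc(OC)cc(Br)c2[C@H]1c1cc(OC)cc(OC)c1 | intermediate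
15 | (2R,3R)-4-bromo-3-(3,5-dimethoxyphenyl)-6-methoxy-2,3-dihydro-1-benzofuran-2-carboxylic acid | OC(=O)[C@@H]1Oc2cc(OC)cc(Br)c2[C@H]1c1cc(OC)cc(OC)c1 | intermediate
16 | 1-iodo-4-methoxybenzene (4-iodoanisole) | COc1ccc(I)cc1 | starting material
17 | (2R,3R)-4-bromo-3-(3,5-dimethoxyphenyl)-6-methoxy-2-(4-methoxyphenyl)-2,3-dihydro-1-benzofuran | Brc1cc(OC)cc2c1[C@@H](c1cc(OC)cc(OC)c1)[C@H](c1ccc(OC)cc1)O2 | intermediate
18 | (DHB3-yl)lithium | [Li]c1cc(OC)cc2c1[C@@H](c1cc(OC)cc(OC)c1)[C@H](c1ccc(OC)cc1)O2 | intermediate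
19 | (2R,3R)-3-(3,5-dimethoxyphenyl)-6-methoxy-2-(4-methoxyphenyl)-2,3-dihydro-1-benzofuran-4-carbaldehyde | O=Cc1cc(OC)cc2c1[C@@H](c1cc(OC)cc(OC)c1)[C@H](c1ccc(OC)cc1)O2 | intermediate
20 | ethynyl(trimethyl)silane | C#C[Si](C)(C)C | starting material
21 | (1S)-1-(DHB3-yl)-3-(trimethylsilyl)prop-2-yn-1-ol | O[C@H](C#C[Si](C)(C)C)c1cc(OC)cc2c1[C@@H](c1cc(OC)cc(OC)c1)[C@H](c1ccc(OC)cc1)O2 | intermediate
22 | (1S)-1-(DHB3-yl)-3-(trimethylsilyl)prop-2-yn-1-yl methanesulfonate | CS(=O)(=O)O[C@H](C#C[Si](C)(C)C)c1cc(OC)cc2c1[C@@H](c1cc(OC)cc(OC)c1)[C@H](c1ccc(OC)cc1)O2 | intermediate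
23 | 4-methoxybenzaldehyde | COc1ccc(C=O)cc1 | starting material
24 | (M)-[3-(DHB3-yl)-1-(trimethylsilyl)propa-1,2-dien-1-yl](ethyl)zinc | CC[Zn]C([Si](C)(C)C)=[C@]=C([H])c1cc(OC)cc2c1[C@@H](c1cc(OC)cc(OC)c1)[C@H](c1ccc(OC)cc1)O2 | intermediate
25 | (1R,2R)-2-(DHB3-yl)-1-(4-methoxyphenyl)-4-(trimethylsilyl)but-3-yn-1-ol (anti) | O[C@@H](c1ccc(OC)cc1)[C@@H](C#C[Si](C)(C)C)c1cc(OC)cc2c1[C@@H](c1cc(OC)cc(OC)c1)[C@H](c1ccc(OC)cc1)O2 | intermediate
26 | trichloroethylene | ClC=C(Cl)Cl | starting material
27 | (E)-1,2-dichloroethenyl ether of alcohol 25 (both centres as in 25) | Cl/C=C(/Cl)O[C@@H](c1ccc(OC)cc1)[C@@H](C#C[Si](C)(C)C)c1cc(OC)cc2c1[C@@H](c1cc(OC)cc(OC)c1)[C@H](c1ccc(OC)cc1)O2 | intermediate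
28 | 2-lithioethynyl ether of alcohol 25 | [Li]C#CO[C@@H](c1ccc(OC)cc1)[C@@H](C#C[Si](C)(C)C)c1cc(OC)cc2c1[C@@H](c1cc(OC)cc(OC)c1)[C@H](c1ccc(OC)cc1)O2 | intermediate
29 | triethyl({[(1R,2R)-2-(DHB3-yl)-1-(4-methoxyphenyl)-4-(trimethylsilyl)but-3-yn-1-yl]oxy}ethynyl)silane | CC[Si](CC)(CC)C#CO[C@@H](c1ccc(OC)cc1)[C@@H](C#C[Si](C)(C)C)c1cc(OC)cc2c1[C@@H](c1cc(OC)cc(OC)c1)[C@H](c1ccc(OC)cc1)O2 | intermediate
30 | triethyl({[(1R,2S)-2-(DHB3-yl)-1-(4-methoxyphenyl)but-3-yn-1-yl]oxy}ethynyl)silane | CC[Si](CC)(CC)C#CO[C@@H](c1ccc(OC)cc1)[C@@H](C#C)c1cc(OC)cc2c1[C@@H](c1cc(OC)cc(OC)c1)[C@H](c1ccc(OC)cc1)O2 | intermediate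
31 | (2R,3R)-4-bromo-3-(3,5-dimethoxyphenyl)-6-methoxy-2-[(2R,3R)-3-(DHB3-yl)-2-(4-methoxyphenyl)-7-(triethylsilyl)-2,3-dihydro-1-benzofuran-5-yl]-2,3-dihydro-1-benzofuran | Brc1cc(OC)cc2c1[C@@H](c1cc(OC)cc(OC)c1)[C@H](c1cc([Si](CC)(CC)CC)c3c(c1)[C@@H](c1cc(OC)cc4c1[C@@H](c1cc(OC)cc(OC)c1)[C@H](c1ccc(OC)cc1)O4)[C@H](c1ccc(OC)cc1)O3)O2 | intermediate
32 | (2R,3R)-4-bromo-3-(3,5-dimethoxyphenyl)-6-methoxy-2-[(2R,3R)-3-(DHB3-yl)-2-(4-methoxyphenyl)-2,3-dihydro-1-benzofuran-5-yl]-2,3-dihydro-1-benzofuran | Brc1cc(OC)cc2c1[C@@H](c1cc(OC)cc(OC)c1)[C@H](c1ccc3c(c1)[C@@H](c1cc(OC)cc4c1[C@@H](c1cc(OC)cc(OC)c1)[C@H](c1ccc(OC)cc1)O4)[C@H](c1ccc(OC)cc1)O3)O2 | intermediate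
33 | 1-ethenyl-4-methoxybenzene (4-methoxystyrene) | C=Cc1ccc(OC)cc1 | starting material
34 | nonamethyl ether of the target: compound 32 with (E)-2-(4-methoxyphenyl)ethenyl in place of bromine | COc1ccc(/C=C/c2cc(OC)cc3c2[C@@H](c2cc(OC)cc(OC)c2)[C@H](c2ccc4c(c2)[C@@H](c2cc(OC)cc5c2[C@@H](c2cc(OC)cc(OC)c2)[C@H](c2ccc(OC)cc2)O5)[C@H](c2ccc(OC)cc2)O4)O3)cc1 | intermediate
35 | CNP0184803.1: (E)-stilbene trimer with three trans-(2R,3R)-2,3-dihydrobenzofurans and nine free phenols | Oc1ccc(/C=C/c2cc(O)cc3c2[C@@H](c2cc(O)cc(O)c2)[C@H](c2ccc4c(c2)[C@@H](c2cc(O)cc5c2[C@@H](c2cc(O)cc(O)c2)[C@H](c2ccc(O)cc2)O5)[C@H](c2ccc(O)cc2)O4)O3)cc1 | target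

## Step count and risks

Total step count: 20. Longest linear sequence: 18 steps (steps 1–4, 6, 7, 9–20).

**Step 17 (key cycloaddition).** The hindered alkyne 14 may be taken up too slowly by the ruthenacycle, so that 30 is lost to self-cycloaddition or to thermal rearrangement of its ynol ether before the cross reaction occurs. The fallback sets out from 30 and joins the halves at the sp3 carbon instead. Diyne 30 is cyclotrimerised under the same ruthenium catalysis with a large excess of the small alkyne 2-ethynyl-4,4,5,5-tetramethyl-1,3,2-dioxaborolane, which should give the ring B pinacol boronate F1 (boron on B1, silicon on B3). Copper-mediated iododeboronation (CuI, 1,10-phenanthroline, KI, air, MeOH/H2O) converts it to the aryl iodide F2. The photoredox/nickel decarboxylative arylation of step 10, now run between acid 15 and F2, forms the C2(DHB1)–B1 bond trans to the C3 aryl group and comes back to the route at 31.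

**Step 14 (allenylzinc addition).** Chirality transfer may erode through ionisation of the benzylic propargylic mesylate or racemisation of the aryl-substituted allenylzinc, and the anti/syn ratio may be low with the electron-rich aldehyde. The fallback sets out from alcohol 21 and uses a configurationally stable allenylboron reagent. Alcohol 21 is converted to the methyl carbonate F3 (ClCO2Me, pyridine). Copper-catalysed anti-SN2′ borylation (CuOt-Bu, Xantphos, B2pin2, THF) gives the allenyl pinacolboronate F4. Heating F4 with aldehyde 23 in toluene should give, through a closed six-membered SE2′ transition state, the same anti alcohol after aqueous cleavage of the borate, and the route is rejoined at 25.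

**Step 20 (global demethylation).** Protonation of the electron-rich stilbene under BBr3 or HBr may trigger cyclisation of a neighbouring dimethoxyphenyl ring onto the benzylic cation, or E/Z isomerisation, before all nine ethers are cleaved. The fallback sets out from bromide 32 and removes the methyl groups before the stilbene exists. BBr3 on 32 gives the octaphenol bromide F5, and Ac2O/pyridine gives the octaacetate F6. Heck reaction of F6 with 4-acetoxystyrene under the conditions of step 19 gives the nonaacetate F7. Mild methanolysis (K2CO3 cat., MeOH, 0 °C) then comes back to the route at the target 35.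

Further compounds
F1 | step 17 | (2R,3R)-3-(DHB3-yl)-2-(4-methoxyphenyl)-5-(4,4,5,5-tetramethyl-1,3,2-dioxaborolan-2-yl)-7-(triethylsilyl)-2,3-dihydro-1-benzofuran | CC1(C)OB(OC1(C)C)c1cc([Si](CC)(CC)CC)c2c(c1)[C@@H](c1cc(OC)cc3c1[C@@H](c1cc(OC)cc(OC)c1)[C@H](c1ccc(OC)cc1)O3)[C@H](c1ccc(OC)cc1)O2
F2 | step 17 | (2R,3R)-3-(DHB3-yl)-5-iodo-2-(4-methoxyphenyl)-7-(triethylsilyl)-2,3-dihydro-1-benzofuran | Ic1cc([Si](CC)(CC)CC)c2c(c1)[C@@H](c1cc(OC)cc3c1[C@@H](c1cc(OC)cc(OC)c1)[C@H](c1ccc(OC)cc1)O3)[C@H](c1ccc(OC)cc1)O2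
F3 | step 14 | (1S)-1-(DHB3-yl)-3-(trimethylsilyl)prop-2-yn-1-yl methyl carbonate | COC(=O)O[C@H](C#C[Si](C)(C)C)c1cc(OC)cc2c1[C@@H](c1cc(OC)cc(OC)c1)[C@H](c1ccc(OC)cc1)O2
F4 | step 14 | (P)-2-[3-(DHB3-yl)-1-(trimethylsilyl)propa-1,2-dien-1-yl]-4,4,5,5-tetramethyl-1,3,2-dioxaborolane | CC1(C)OB(OC1(C)C)C([Si](C)(C)C)=[C@]=C([H])c1cc(OC)cc2c1[C@@H](c1cc(OC)cc(OC)c1)[C@H](c1ccc(OC)cc1)O2
F5 | step 20 | octaphenol bromide (compound 32 with all eight methyl ethers cleaved) | Brc1cc(O)cc2c1[C@@H](c1cc(O)cc(O)c1)[C@H](c1ccc3c(c1)[C@@H](c1cc(O)cc4c1[C@@H](c1cc(O)cc(O)c1)[C@H](c1ccc(O)cc1)O4)[C@H](c1ccc(O)cc1)O3)O2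
F6 | step 20 | octaacetate of F5 | Brc1cc(OC(C)=O)cc2c1[C@@H](c1cc(OC(C)=O)cc(OC(C)=O)c1)[C@H](c1ccc3c(c1)[C@@H](c1cc(OC(C)=O)cc4c1[C@@H](c1cc(OC(C)=O)cc(OC(C)=O)c1)[C@H](c1ccc(OC(C)=O)cc1)O4)[C@H](c1ccc(OC(C)=O)cc1)O3)O2
F7 | step 20 | nonaacetate of the target 35 | CC(=O)Oc1ccc(/C=C/c2cc(OC(C)=O)cc3c2[C@@H](c2cc(OC(C)=O)cc(OC(C)=O)c2)[C@H](c2ccc4c(c2)[C@@H](c2cc(OC(C)=O)cc5c2[C@@H](c2cc(OC(C)=O)cc(OC(C)=O)c2)[C@H](c2ccc(OC(C)=O)cc2)O5)[C@H](c2ccc(OC(C)=O)cc2)O4)O3)cc1
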